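**Retrosynthetic overview**
1. Target ⇐ phenol deacetylation, C10 tigloylation, hydroxyl-directed reduction of a C10 enone and C6 aroylation of a cis-fused bicyclic 4,6-dihydroxy enone.
2. Bicyclic enone ⇐ seven-membered ring closed last at C6–C7 by a chelation-controlled carbonyl-ene cyclisation of a keto aldehyde, itself the photodeconjugated form of a senecioyl ketone.
3. Senecioyl ketone ⇐ C1–C10 bond and the quaternary centre by a visible-light acyl-radical conjugate addition of 3-methylbut-2-enoic acid to a cyclopentene carbaldehyde.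
4. Cyclopentene carbaldehyde ⇐ five-membered ring made first, by ozonolysis/aldol ring contraction of (S)-terpinen-4-ol, whose carbinol carbon becomes C4 and relays to C1, C5, C6 and C10.

Assumption: (S)-(+)-terpinen-4-ol is bought in high enantiomeric purity.
Numbering: daucane locants are used (C1 quaternary methyl carbon, C4 isopropyl carbinol, C5 ring-fusion CH, C6 and C10 oxygenated carbons, C8=C9 alkene); the ring fusion is cis (1-methyl and 5-H on the same face).

Step 1
Reactants: 1 (S)-(+)-terpinen-4-ol
Product: 2 triethyl{[(1S)-4-methyl-1-(propan-2-yl)cyclohex-3-en-1-yl]oxy}silane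
Conditions: TESOTf (1.3 equiv), 2,6-lutidine (2 equiv), CH2Cl2, 0 °C → rt
Reagents that add atoms: triethylsilyl trifluoromethanesulfonate, CC[Si](CC)(CC)OS(=O)(=O)C(F)(F)F
Why: Silyl-triflate O-silylation of the hindered tertiary alcohol masks the hydroxyl so that it cannot be lost by E1cB elimination in the enamine aldol condensation of step 2; the purchased stereocentre (C4) is untouched.

Step 2
Reactants: 2 triethyl{[(1S)-4-methyl-1-(propan-2-yl)cyclohex-3-en-1-yl]oxy}silane
Product: 6 (5R)-5-hydroxy-2-methyl-5-(propan-2-yl)cyclopent-1-ene-1-carbaldehyde, via ozonide 3 (not isolated), via keto aldehyde 4 (not isolated), via silyl enal 5 (not isolated)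
Conditions: O3, CH2Cl2, −78 °C; PPh3 (1.1 equiv), −78 °C → rt; piperidine (0.3 equiv), AcOH (0.3 equiv), 40 °C; 2 M HCl, THF, rt
Reagents that add atoms: ozone, [O-][O+]=O
Why: Ozonolysis of the trisubstituted alkene followed by a piperidinium-acetate enamine aldol condensation (aldehyde α-carbon onto the methyl ketone, 5-exo, by analogy with the limonene-derived keto aldehyde) contracts the ring to the cyclopentene carbaldehyde, and acid then cleaves the silyl ether; the carbinol stereocentre is not involved.

Step 3
Reactants: 6 (5R)-5-hydroxy-2-methyl-5-(propan-2-yl)cyclopent-1-ene-1-carbaldehyde; 7 3-methylbut-2-enoic acid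
Product: 9 (1R,2R,5R)-2-hydroxy-5-methyl-5-(3-methylbut-2-enoyl)-2-(propan-2-yl)cyclopentane-1-carbaldehyde, via 1-epi keto aldehyde 8 (not isolated)
Conditions: 7 (2.5 equiv), PPh3 (2.5 equiv), 4CzIPN (2 mol%), 2,4,6-collidine (2.5 equiv), MeCN, 450 nm LEDs, 25 °C; then DBU (0.2 equiv), 0 °C → rt
Reagents that add atoms: none
Why: Proposed new method: a deoxygenative photoredox acyl-radical Giese addition that builds a quaternary centre on the fully substituted β-carbon of an enal – excited 4CzIPN oxidises PPh3 to its radical cation, which adds to the carboxylate of 7 and fragments (β-scission) to Ph3P=O and the small nucleophilic σ-acyl radical; with no hydrogen-atom donor present this radical lives until it adds to C1 of 6 (LUMO lowered by the internal O–H···O=C hydrogen bond) on the face anti to the pseudo-axial isopropyl group and syn to the hydroxyl, the α-formyl radical is reduced by the photocatalyst radical anion and protonated, and DBU equilibrates C5 to the all-cis aldehyde (formyl trans to isopropyl); the closest known chemistry is phosphine-mediated photoredox hydroacylation of styrenes and acrylates with aromatic acids and acyl-radical conjugate addition to β-monosubstituted enals.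

Step 4
Reactants: 9 (1R,2R,5R)-2-hydroxy-5-methyl-5-(3-methylbut-2-enoyl)-2-(propan-2-yl)cyclopentane-1-carbaldehyde
Product: 12 (1R,4R,5S,6R)-4,6-dihydroxydauc-8-en-10-one, via deconjugated keto aldehyde 10 (not isolated), via exo-methylene ketone 11 (not isolated)
Conditions: hν (365 nm LEDs), imidazole (5 mol%), CH2Cl2, 0 °C; then Me2AlCl (3.5 equiv), −78 → −20 °C, 1 M HCl quench; then DBU (0.1 equiv), CH2Cl2, 0 °C
Reagents that add atoms: none
Why: Photodeconjugation (photoenolisation of the β,β-dimethyl enone and base-catalysed α-protonation of the dienol) unmasks a 1,1-disubstituted alkene that undergoes a Me2AlCl-promoted type-two carbonyl-ene cyclisation onto the aldehyde held in a six-membered C4–O–AlMeCl chelate, so the tethered alkene can only attack the aldehyde face turned toward C10 and the C6 hydroxyl is set on the same face as the C4 oxygen; DBU then moves the exocyclic alkene into conjugation as C8=C9.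

Step 5
Reactants: 12 (1R,4R,5S,6R)-4,6-dihydroxydauc-8-en-10-one; 13 4-(acetyloxy)benzoyl chloride
Product: 14 (1R,4R,5S,6R)-4-hydroxy-10-oxodauc-8-en-6-yl 4-(acetyloxy)benzoate
Conditions: 13 (1.3 equiv), pyridine (3 equiv), DMAP (0.1 equiv), CH2Cl2, 0 °C → rt
Reagents that add atoms: none
Why: DMAP-catalysed acylation (nucleophilic catalysis) of the only secondary hydroxyl, the tertiary C4–OH being inert, with a weak base so that the new δ-acyloxy enone does not undergo vinylogous β-elimination; no stereocentre is touched.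

Step 6
Reactants: 14 (1R,4R,5S,6R)-4-hydroxy-10-oxodauc-8-en-6-yl 4-(acetyloxy)benzoate
Product: 15 (1R,4R,5S,6R,10R)-4,10-dihydroxydauc-8-en-6-yl 4-(acetyloxy)benzoate
Conditions: NaBH(OAc)3 (4 equiv), MeCN/AcOH (1:1), −20 → 0 °C
Reagents that add atoms: none
Why: Saksena–Evans hydroxyl-directed 1,2-reduction: the tertiary C4–OH, which lies on the concave face directly over C10, binds the acetoxyborohydride and delivers hydride intramolecularly to that face (also the face anti to the angular methyl), giving the C10 alcohol cis to the C1 methyl.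

Step 7
Reactants: 15 (1R,4R,5S,6R,10R)-4,10-dihydroxydauc-8-en-6-yl 4-(acetyloxy)benzoate; 16 (2E)-2-methylbut-2-enoyl chloride
Product: 17 (1R,4R,5S,6R,10R)-4-hydroxy-10-{[(2E)-2-methylbut-2-enoyl]oxy}dauc-8-en-6-yl 4-(acetyloxy)benzoate
Conditions: 16 (2 equiv), pyridine (4 equiv), DMAP (1 equiv), CH2Cl2, rt → 40 °C
Reagents that add atoms: none
Why: DMAP-mediated acylation of the hindered allylic secondary alcohol with retention at C10 (the tertiary C4–OH does not react), using pyridine instead of a trialkylamine to avoid vinylketene formation and E/Z or β,γ-isomerisation of the tigloyl group.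

Step 8
Reactants: 17 (1R,4R,5S,6R,10R)-4-hydroxy-10-{[(2E)-2-methylbut-2-enoyl]oxy}dauc-8-en-6-yl 4-(acetyloxy)benzoate
Product: 18 (1R,4R,5S,6R,10R)-4-hydroxy-10-{[(2E)-2-methylbut-2-enoyl]oxy}dauc-8-en-6-yl 4-hydroxybenzoate
Conditions: NH4OAc (10 equiv), MeOH/H2O (4:1), rt
Reagents that add atoms: none
Why: Chemoselective solvolysis of the phenolic acetate, which is far more electrophilic than the hindered alkyl benzoate and tiglate, frees the phenol without touching either alkyl ester or any stereocentre.

**Compound list**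
1 | (S)-(+)-terpinen-4-ol, (1S)-4-methyl-1-(propan-2-yl)cyclohex-3-en-1-ol | C1C=C(C)CC[C@@]1(O)C(C)C | starting material
2 | triethyl{[(1S)-4-methyl-1-(propan-2-yl)cyclohex-3-en-1-yl]oxy}silane | C1C=C(C)CC[C@@]1(O[Si](CC)(CC)CC)C(C)C | intermediate
3 | ozonide of 2 (1,2,4-trioxolane spanning the former C3=C4 alkene carbons; epimers at those two carbons) | C1C2OOC(C)(O2)CC[C@@]1(O[Si](CC)(CC)CC)C(C)C | intermediate
4 | (3S)-6-oxo-3-(propan-2-yl)-3-[(triethylsilyl)oxy]heptanal | CC(=O)CC[C@@](CC=O)(O[Si](CC)(CC)CC)C(C)C | intermediate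
5 | (5R)-2-methyl-5-(propan-2-yl)-5-[(triethylsilyl)oxy]cyclopent-1-ene-1-carbaldehyde | O=CC1=C(C)CC[C@@]1(O[Si](CC)(CC)CC)C(C)C | intermediate
6 | (5R)-5-hydroxy-2-methyl-5-(propan-2-yl)cyclopent-1-ene-1-carbaldehyde | O=CC1=C(C)CC[C@@]1(O)C(C)C | intermediate
7 | 3-methylbut-2-enoic acid | CC(C)=CC(=O)O | starting material
8 | (1S,2R,5R)-2-hydroxy-5-methyl-5-(3-methylbut-2-enoyl)-2-(propan-2-yl)cyclopentane-1-carbaldehyde (formyl epimer of 9) | O=C[C@H]1[C@@](C(=O)C=C(C)C)(C)CC[C@@]1(O)C(C)C | intermediate
9 | (1R,2R,5R)-2-hydroxy-5-methyl-5-(3-methylbut-2-enoyl)-2-(propan-2-yl)cyclopentane-1-carbaldehyde (formyl, acyl and hydroxyl all cis) | O=C[C@@H]1[C@@](C(=O)C=C(C)C)(C)CC[C@@]1(O)C(C)C | intermediate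
10 | (1R,2R,5R)-2-hydroxy-5-methyl-5-(3-methylbut-3-enoyl)-2-(propan-2-yl)cyclopentane-1-carbaldehyde | O=C[C@@H]1[C@@](C(=O)CC(C)=C)(C)CC[C@@]1(O)C(C)C | intermediate
11 | (1R,4R,5S,6R)-4,6-dihydroxydauc-8(14)-en-10-one (exocyclic methylene on C8) | O=C1CC(=C)C[C@@H](O)[C@@H]2[C@@]1(C)CC[C@@]2(O)C(C)C | intermediate
12 | (1R,4R,5S,6R)-4,6-dihydroxydauc-8-en-10-one | O=C1C=C(C)C[C@@H](O)[C@@H]2[C@@]1(C)CC[C@@]2(O)C(C)C | intermediate
13 | 4-(acetyloxy)benzoyl chloride | CC(=O)Oc1ccc(cc1)C(Cl)=O | starting material
14 | (1R,4R,5S,6R)-4-hydroxy-10-oxodauc-8-en-6-yl 4-(acetyloxy)benzoate | O=C1C=C(C)C[C@@H](OC(=O)c3ccc(OC(C)=O)cc3)[C@@H]2[C@@]1(C)CC[C@@]2(O)C(C)C | intermediate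
15 | (1R,4R,5S,6R,10R)-4,10-dihydroxydauc-8-en-6-yl 4-(acetyloxy)benzoate | O[C@@H]1C=C(C)C[C@@H](OC(=O)c3ccc(OC(C)=O)cc3)[C@@H]2[C@@]1(C)CC[C@@]2(O)C(C)C | intermediate
16 | (2E)-2-methylbut-2-enoyl chloride (tigloyl chloride) | C/C=C(\C)C(Cl)=O | starting material
17 | (1R,4R,5S,6R,10R)-4-hydroxy-10-{[(2E)-2-methylbut-2-enoyl]oxy}dauc-8-en-6-yl 4-(acetyloxy)benzoate | C/C=C(\C)C(=O)O[C@@H]1C=C(C)C[C@@H](OC(=O)c3ccc(OC(C)=O)cc3)[C@@H]2[C@@]1(C)CC[C@@]2(O)C(C)C | intermediate
18 | (1R,4R,5S,6R,10R)-4-hydroxy-10-{[(2E)-2-methylbut-2-enoyl]oxy}dauc-8-en-6-yl 4-hydroxybenzoate | C/C=C(\C)C(=O)O[C@@H]1C=C(C)C[C@@H](OC(=O)c2ccc(O)cc2)[C@@H]2[C@@]1(C)CC[C@@]2(O)C(C)C | target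

**Totals**
Total step count: 8. Longest linear sequence: 8 steps (1 → 18); compounds 7, 13 and 16 are purchased.

**Three steps most likely to fail**

Step 3 (the proposed new method). The acyl radical must add intermolecularly to a tetrasubstituted alkene carbon. Competing paths are attack of the Ph3P radical cation on the tertiary allylic alcohol and reaction of the unsaturated acyl radical through its ketenyl-alkyl form. The fallback uses known chemistry, sets out from 6 and comes back at 9. A TMSCl-accelerated, CuBr·SMe2-mediated conjugate addition of vinylmagnesium bromide to 6 (THF, −78 °C), followed by acid hydrolysis of the silyl enol ether and DBU equilibration, gives the C1-vinyl aldehyde F1, with the vinyl group anti to isopropyl. NaBH4 reduces it to the diol F2. Ozonolysis of the vinyl group (O3, then PPh3) gives the hydroxy aldehyde F3, which sits in equilibrium with its lactol. Addition of 2-methylprop-1-enylmagnesium bromide gives the triol F4. A double Swern oxidation (primary alcohol to aldehyde, allylic alcohol to enone) returns 9.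

Step 4. The photodeconjugated ketone can reconjugate before cyclising, and Me2AlCl can transfer methyl to the hindered aldehyde. The fallback sets out from 9 and comes back at 12. It is an anionic, thermodynamically controlled vinylogous aldol cyclisation: LiOtBu (2.2 equiv) in THF at −20 → 0 °C deprotonates the enone γ-methyl reversibly, and the dienolate terminus adds to the aldehyde chelated to the C4–OLi group (7-enolendo-exo-trig). The same chelate controls C6. This fallback makes no further compound (none F0).

Step 6. The tertiary hydroxyl may exchange onto boron too slowly, so that background external hydride delivery lowers the selectivity at C10. The fallback sets out from 12 and comes back at 15. The order of operations is reversed: Me4NBH(OAc)3 in MeCN/AcOH reduces the diol ketone 12, where the readily exchanged secondary C6–OH and the C4–OH, both on the concave face, anchor the hydride, giving the triol F5. Site-selective acylation of the less hindered C6–OH (the C10–OH is neopentyl and allylic) with 13 (1.05 equiv, pyridine, −20 °C) then gives 15.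

**Further compounds**
F1 | step 3 | (1R,2R,5S)-5-ethenyl-2-hydroxy-5-methyl-2-(propan-2-yl)cyclopentane-1-carbaldehyde | O=C[C@@H]1[C@@](C=C)(C)CC[C@@]1(O)C(C)C
F2 | step 3 | diol from reduction of the formyl group of F1 to hydroxymethyl | OC[C@@H]1[C@@](C=C)(C)CC[C@@]1(O)C(C)C
F3 | step 3 | hydroxy aldehyde from ozonolysis of the vinyl group of F2 (open form of the lactol) | OC[C@@H]1[C@@](C=O)(C)CC[C@@]1(O)C(C)C
F4 | step 3 | triol from 2-methylprop-1-enyl addition to F3 (both epimers at the new carbinol) | OC[C@@H]1[C@@](C(O)C=C(C)C)(C)CC[C@@]1(O)C(C)C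
F0 | step 4 | none | none
F5 | step 6 | (1R,4R,5S,6R,10R)-dauc-8-ene-4,6,10-triol | O[C@@H]1C=C(C)C[C@@H](O)[C@@H]2[C@@]1(C)CC[C@@]2(O)C(C)C
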